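**Conventions.** Atom numbers are the germacrane numbers of the target (C1–C15). In the decalin intermediates the face carrying the angular methyl C14 and H5 is called α, the other face β. Compound numbers 1–36 are fixed by the compound list after the steps.

## Analysis of the target

The target is a germacranolide: a ten-membered carbocycle (C1–C10) fused at C6/C7 to an α-methylene-γ-butyrolactone (O6–C12(=O)–C11(=C13)–C7). The ring carries four stereocentres, C1 (R, hydroperoxide), C6 (S), C7 (R) and C8 (S). O6 and C11 are cis (cis-fused lactone) and O8 is trans to C11; a fifth centre (3′R) sits in the 3,4-dihydroxy-2-methylenebutanoate on O8. The C4=C5 alkene has its ring bonds cis and bears the C15 acetate (CIP descriptor E, because C15 is oxygenated); C10=C14 is exocyclic. Sensitive groups are the secondary allylic hydroperoxide, two acrylate-type Michael acceptors, the allylic acetate, and a free 1,2-diol next to an acrylate ester, which lactonises under base with loss of the C8 alcohol. The difficulty is a medium ring with defined alkene geometry next to a contiguous C6–C8 triad, with the hydroperoxide introduced last. The strategy rests on two observations. C1–OOH/C10=C14 is the ene product of an (E)-C1=C10 alkene. That alkene and the ring-cis C4=C5 alkene with its C15 oxygen lie 1,5 across the ring, which is the pattern obtained when a C5–C10-bonded cis-decalin carrying C1–B and a C4 spiro-epoxide unzips.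

## Retrosynthetic reasoning

**36 ⇒ 35.** The C1–O bond and the C10=C14 alkene are traced back to an (E)-C1=C10 alkene by an ene photo-oxygenation. It is placed last because no other step tolerates the hydroperoxide; the other four alkenes of 35 are electron-poor or deactivated by allylic oxygen.

**35 ⇒ 29 + 33.** The C8 ester bond is cut, giving alcohol 29 and the acetonide-protected acid 33 (via ester 34). Acid 33 comes from the chiral-pool alcohol 30 through aldehyde 31 and enal 32, so the 3′R centre is bought, not made.

**29 ⇒ 27 ⇒ 24 ⇒ 21.** The C11=C13 methylene is removed (enolate Mannich methylenation of lactone 24) and the lactone carbonyl is traced to the cyclic acetal of 22. C12 is kept at the acetal level until the ring is open because the fragmentation uses an organolithium. The C15 acetate is put on only after the enolate step (28 ⇒ 29).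

**21 ⇒ 19 (key disconnection).** The C5–C10 bond is re-formed: the 1,5-diene of 21 becomes cis-decalin 19 with an equatorial C1 boronate and an equatorial C4–O spiro-epoxide bond, both antiperiplanar to C5–C10. This is chosen because the ring, both alkene geometries and the C15 oxygen come from one bond cleavage, and no medium-ring cyclisation is needed. Relative to the simplest form of this precursor, O6 and C12 are tied together as a cyclic 4-methoxybenzyl acetal, the form in which the radical cyclisation below delivers them.

**19 ⇒ 18 ⇒ 14.** The epoxide is traced to the 4(15)-alkene; oxygen must enter anti to the syn-axial C14 methyl. The C1–B bond is traced to the C1 ketone through alcohol 15 and xanthate 16 by radical borylation. Hydrogenation of a C1 alkenyl boronate was considered and rejected: the β face of C1 is covered by O6, hydrogen would arrive from the methyl face and boron would end trans to C14, the epimer that cannot fragment. Forming the C–B bond itself from the open α face gives the required epimer.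

**14 ⇒ 11 ⇒ 7 + 10.** The C7–C11 and C8–O bonds are cut together: a haloacetal radical cyclisation from O6 onto C7=C8 with oxygen capture at C8. The 5-exo closure forces C11 cis to O6, and oxygen enters C8 from the open α face, so C7 and C8 follow from C6.

**7 ⇒ 6 ⇒ 5 ⇒ 4 ⇒ 2 + 3.** The C4 methylene goes back to the C4 ketone, ring A to the methoxy-enedione, and the cis-decalin to a Diels–Alder reaction of diene 2 with quinone 3. This forms C5–C6 and C9–C10 and sets C5, C6 and C10; it delivers both carbonyls (C1, C4), the C6 oxygen and the C7=C8 alkene in one step.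

## Alternatives that were turned down

**Alternative 1:** Disconnection of C10–C14 and C1–C2 on an open C3–C15 chain. Forward, a zirconium-catalysed syn-methylalumination of a terminal C1≡C10 alkyne is followed by opening of a two-carbon epoxide by the alkenyl alanate, giving the (E)-alkene A1 with the C4≡C5 alkyne intact. In its favour: the reaction type is well established, the (E)-geometry is secure, and three components are joined. Against it here: the ring is not made; the C3–C4 bond and the reduction of the alkyne remain; the C6–C8 triad has to be built acyclically beforehand; and the Lewis-acidic aluminium meets an acetal and a benzylic ether. On precedent and on the C1=C10 geometry this route is stronger. The chosen route offers ring, both alkenes and the C15 oxygen from one stereospecific event on a decalin assembled in a few steps.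

**Alternative 2:** Disconnection of O–C6 and O–C15 on a preformed ten-membered triene acid. Forward, a palladium-catalysed oxidative 1,4-acetoxy-lactonisation of the C6=C5–C4=C15 diene closes the lactone and shifts the alkene to C4=C5, giving A2. In its favour: lactone, acetate and alkene shift in one step, ending on a very late intermediate (A2 differs from 27 only at C15). Against it: the ten-membered ring must already exist, so the hard problem is deferred; the C4=C5 geometry depends on the syn/anti form of the π-allyl intermediate; the cis-lactone needs a defined face of attack that nothing enforces; and the C1=C10 alkene competes for palladium. It is more step-economic at the end. The chosen route fixes the C4=C5 geometry by stereoelectronics and builds the lactone by routine steps.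

**Alternative 3:** Disconnection of C3–C4. Forward, hydroboration of the terminal alkene of a C1–C3 diene and intramolecular B-alkyl Suzuki coupling with a C4 vinyl iodide closes the ring to A3. In its favour: a known macrocyclisation class, both alkene geometries preset, mild conditions; on precedent for the ring-forming step it is as strong or stronger. Against it: closure of a strained ten-membered ring needs high dilution and competes with protodeboronation, β-hydride elimination and oligomerisation; hydroboration must discriminate within a 1,3-diene and against the vinyl iodide; the acyclic precursor with the triad, a (Z)-iodoalkene and an (E)-diene is a long linear synthesis. The chosen route pays no cyclisation entropy and takes its stereocentres from one cycloaddition and one radical cyclisation, at the price of an unprecedented key step.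

Key step: step 14

**Remarks (assumptions).**
- The sense of induction of the oxazaborolidinium catalyst in step 2 is assumed from its usual pre-transition-state model; if the antipode forms, the enantiomeric catalyst is used and nothing else changes.
- C12 (acetal or lactol carbon, 11–23) and C11 (25, 26) are epimer mixtures that converge later; their SMILES leave these centres undefined. The C1 configuration of 15 and 16 is inconsequential.

## Route

Step 1
Reactants: 1 (E)-but-2-enal
Product: 2 (E)-1-(tert-butyldimethylsilyloxy)buta-1,3-diene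
Conditions: TBSOTf, Et3N, Et2O, 0 → 23 °C
Reagents that add atoms: tert-butyldimethylsilyl triflate, CC(C)(C)[Si](C)(C)OS(=O)(=O)C(F)(F)F
Why: Soft enolisation of the enal: O-silylation and γ-deprotonation give the (E)-dienyl silyl ether; no stereocentre is formed.

Step 2
Reactants: 2 (E)-1-(tert-butyldimethylsilyloxy)buta-1,3-diene; 3 2-methoxy-5-methyl-1,4-benzoquinone
Product: 4 (5S,6R,10S) cis-fused cycloadduct: 6β-silyloxy-3-methoxy-10α-methyl-5α-H-decalin-2,7-diene-1,4-dione
Conditions: (R)-α,α-diphenylprolinol-derived B-(o-tolyl)oxazaborolidine (20 mol %), HNTf2 (18 mol %), CH2Cl2, −78 → −40 °C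
Reagents that add atoms: none
Why: Catalytic enantioselective Diels–Alder reaction: only the methyl-bearing quinone alkene reacts (the other is a deactivated vinylogous ester), the carbonyl next to its CH carbon directs the diene CH2 terminus to the methyl-bearing carbon (C9–C10) and the silyloxy terminus to C5, and the endo transition state gives the cis fusion with O6 trans to H5; the catalyst selects the quinone face.

Step 3
Reactants: 4 cycloadduct
Product: 5 (5S,6R,10S)-6β-silyloxy-10α-methyl-cis-decal-7-ene-1,4-dione
Conditions: SmI2 (5 equiv), THF/MeOH, −78 °C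
Reagents that add atoms: none
Why: SmI2 reduces the ene-dione alkene and reductively cleaves the C3 methoxy group α to the C4 ketone, both standard reactions; the isolated C7=C8 alkene and the ring fusion are untouched at −78 °C.

Step 4
Reactants: 5 cis-decalindione
Product: 6 6β-silyloxy-4-methylene-10α-methyl-cis-decal-7-en-1-one
Conditions: Zn, CH2Br2, TiCl4, THF/CH2Cl2, 0 → 23 °C
Reagents that add atoms: dibromomethane, BrCBr
Why: Takai–Lombardo methylenation is non-basic, so the β-silyloxy ketone neither eliminates nor epimerises at C5; the C1 carbonyl, flanked by the quaternary C10, should react much more slowly than C4.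

Step 5
Reactants: 6 methylene ketone
Product: 7 6β-hydroxy-4-methylene-10α-methyl-cis-decal-7-en-1-one
Conditions: HF·pyridine, pyridine, THF, 0 → 23 °C
Reagents that add atoms: none
Why: Fluoride desilylation under buffered conditions; with C4 no longer a ketone the free C6 alcohol cannot undergo retro-aldol or β-elimination.

Step 6
Reactants: 8 4-methoxybenzyl alcohol; 9 vinyl acetate
Product: 10 4-methoxybenzyl vinyl ether
Conditions: [Ir(cod)Cl]2 (1 mol %), Na2CO3 (0.6 equiv), toluene, 100 °C
Reagents that add atoms: none
Why: Iridium-catalysed transfer vinylation of a primary alcohol with vinyl acetate, a known preparation of vinyl ethers.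

Step 7
Reactants: 7 allylic alcohol; 10 4-methoxybenzyl vinyl ether
Product: 11 C6 O-[2-bromo-1-(4-methoxybenzyloxy)ethyl] mixed acetal of 7
Conditions: NBS, CH2Cl2, −40 → 0 °C
Reagents that add atoms: N-bromosuccinimide, O=C1CCC(=O)N1Br
Why: Bromoacetalisation: the electron-rich enol ether is brominated selectively and the oxocarbenium ion is captured by the C6 hydroxyl; the two ring alkenes are far less nucleophilic.

Step 8
Reactants: 11 bromoacetal
Product: 13 tricyclic acetal with 7β-C11 and 8α-hydroxyl, via C8 hydroperoxide 12 (not isolated)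
Conditions: Bu3SnH (syringe pump), Et3B (cat.), dry air, toluene, 0 °C; then PPh3
Reagents that add atoms: dioxygen, O=O
Why: Ueno–Stork haloacetal radical cyclisation with oxygen trapping, a known variant: 5-exo closure from the O6 tether puts C11 on C7 cis to O6, the C8 radical takes up O2 from the open α face (the β face carries O6 and C1 syn-axial), and PPh3 reduces the hydroperoxide; this sets C7 and C8.

Step 9
Reactants: 13 C8 alcohol
Product: 14 8α-tert-butyldimethylsilyl ether of 13
Conditions: TBSCl, imidazole, DMF, 23 °C
Reagents that add atoms: tert-butyldimethylsilyl chloride, CC(C)(C)[Si](C)(C)Cl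
Why: Silylation of an equatorial secondary alcohol; TBSCl/imidazole is chosen over the triflate so that the mixed acetal is not ionised.

Step 10
Reactants: 14 silyl ether ketone
Product: 15 C1 alcohol (1β-OH expected)
Conditions: NaBH4, MeOH/THF, 0 → 23 °C
Reagents that add atoms: none
Why: Hydride reduction of the only carbonyl; hydride should enter from the α face because O6 covers the β face; the C1 configuration is lost in step 12.

Step 11
Reactants: 15 C1 alcohol
Product: 16 C1 O-alkyl S-methyl xanthate
Conditions: NaH, CS2, THF, 0 °C; then MeI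
Reagents that add atoms: carbon disulfide, S=C=S; iodomethane, CI
Why: Standard xanthate formation; the small linear CS2 reaches even a hindered secondary alkoxide.

Step 12
Reactants: 16 xanthate
Product: 18 1α-pinacol boronate with 4(15)-alkene, via catechol boronate 17 (not isolated)
Conditions: B2cat2, DMF, blue LEDs, 25 °C; then pinacol, Et3N
Reagents that add atoms: bis(catecholato)diboron, B1(Oc2ccccc2O1)B1Oc2ccccc2O1; pinacol, CC(C)(O)C(C)(C)O
Why: Radical-chain deoxygenative borylation of a secondary alkyl xanthate: the C1 radical is captured by DMF-ligated B2cat2 on the α face, because the β lobe of C1 points at O6 (syn-axial on ring B), so boron ends cis to C14 and equatorial; pinacol then exchanges the catechol ligand.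

Step 13
Reactants: 18 pinacol boronate alkene
Product: 19 cis-decalin key precursor: 1α-Bpin and 4β-O spiro-epoxide (C15 α) with 5α-H, fused O6/C12 4-methoxybenzyl acetal (C11 β), 8α-OTBS, 10α-CH3
Conditions: dimethyldioxirane (acetone), CH2Cl2, −20 → 0 °C
Reagents that add atoms: dimethyldioxirane, CC1(C)OO1
Why: Neutral dioxirane epoxidation of the 1,1-disubstituted alkene; oxygen should enter on the β (equatorial) face because the α face is blocked by the syn-axial C14 methyl, and the acid-free electrophilic oxidant should spare the C–B bond and the acetal.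

Step 14
Reactants: 19 boronate epoxide
Product: 21 cyclodeca-1(10),4-diene with (E)-C1=C10 and ring-cis C4=C5 and free C15 hydroxyl, via lithium borate 20 (not isolated)
Conditions: CH3Li (1.05 equiv), Et2O/THF, −78 °C; then LiClO4 (Et2O), −78 → 23 °C; aq. NaHCO3
Reagents that add atoms: none
Why: Proposed new method: CH3Li adds to boron to give borate 20, whose C1–B bond is a strong σ donor; in the chair–chair conformer with C9 equatorial and C6 axial on ring A, the equatorial C1–B bond, the C5–C10 bond and the equatorial C4–O bond of the LiClO4-activated epoxide are antiperiplanar, so a concerted seven-centre Grob-type fragmentation forms C1=C10 and C4=C5, breaks C5–C10 and releases the C15 alkoxide and CH3Bpin. The closest known reactions are the fragmentation of borates of decalin sulfonates to cyclodeca-1,5-dienes and the Grob fragmentation of epoxy alkoxides; a borate electrofuge paired with an epoxide nucleofuge at a fully substituted carbon is not precedented. The ten-membered ring is not closed but unveiled by cleavage of the ring-fusion bond, so no cyclisation entropy or transannular strain is paid in a ring-closing transition state. No stereocentre is formed: C1, C4, C5 and C10 become sp2 and C6–C8 are untouched. Geometry is stereospecific: equatorial C9 is anti to C2, which gives (E)-C1=C10, and axial C6 is gauche to C3 and anti to C15, which gives the ring-cis C4=C5 with C15 trans to C6. The step needs attack of CH3Li at boron before the epoxide (fast at −78 °C with one equivalent) and fragmentation faster than Lewis-acid rearrangement of the epoxide to the C15 aldehyde; the equatorial C7 and C8 substituents bias ring B toward the reactive conformer.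

Step 15
Reactants: 21 cyclodecadiene alcohol
Product: 22 C15/C8 bis(tert-butyldimethylsilyl) ether
Conditions: TBSCl, imidazole, DMF, 0 °C
Reagents that add atoms: tert-butyldimethylsilyl chloride, CC(C)(C)[Si](C)(C)Cl
Why: Silylation of the primary allylic alcohol so that it survives the oxidant and the enolate chemistry that follow.

Step 16
Reactants: 22 bis-silyl ether
Product: 23 6,12-lactol
Conditions: DDQ, CH2Cl2/pH 7 buffer, 0 °C
Reagents that add atoms: none
Why: Oxidative cleavage of the 4-methoxybenzyl acetal (as for 4-methoxybenzyl glycosides) frees the lactol without protic acid, which the cyclodecadiene would not tolerate.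

Step 17
Reactants: 23 lactol
Product: 24 cis-fused 6,12-lactone
Conditions: Dess–Martin periodinane, NaHCO3, CH2Cl2, 0 → 23 °C
Reagents that add atoms: none
Why: Lactol-to-lactone oxidation under buffered conditions; no other free hydroxyl is present.

Step 18
Reactants: 24 lactone
Product: 27 α-methylene lactone, via Mannich base 25 (not isolated), via ammonium iodide 26 (not isolated)
Conditions: LiN(SiMe3)2, THF, −78 °C; CH2=NMe2+ I−, −78 → 23 °C; then MeI, MeOH; then aq. NaHCO3
Reagents that add atoms: N,N-dimethylmethyleneiminium iodide, C=[N+](C)C.[I-]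
Why: Classical lactone α-methylenation: enolate Mannich reaction, N-methylation and β-elimination; only C11 is deprotonated, so C7 is not at risk, and no other enolisable ester is present at this stage.

Step 19
Reactants: 27 bis-silyl α-methylene lactone
Product: 28 C8,C15-diol
Conditions: HF·pyridine, pyridine, THF, 0 → 23 °C
Reagents that add atoms: none
Why: Buffered fluoride removes both silyl ethers; the conditions are too weakly basic for translactonisation to O8 or conjugate addition.

Step 20
Reactants: 28 diol
Product: 29 C15 acetate with free C8 hydroxyl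
Conditions: Ac2O (1.1 equiv), 2,4,6-collidine, CH2Cl2, −20 °C
Reagents that add atoms: acetic anhydride, CC(=O)OC(C)=O
Why: Selective acetylation of the primary allylic alcohol over the hindered secondary C8 alcohol next to the ring fusion.

Step 21
Reactants: 30 (R)-2-(2,2-dimethyl-1,3-dioxolan-4-yl)ethanol
Product: 31 (R)-2-(2,2-dimethyl-1,3-dioxolan-4-yl)acetaldehyde
Conditions: Dess–Martin periodinane, NaHCO3, CH2Cl2, 0 → 23 °C
Reagents that add atoms: none
Why: Mild oxidation of the primary alcohol; the stereocentre is not α to the new carbonyl.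

Step 22
Reactants: 31 aldehyde
Product: 32 2-[(4R)-2,2-dimethyl-1,3-dioxolan-4-yl]prop-2-enal
Conditions: CH2=NMe2+ I−, Et3N, CH2Cl2, 23 °C
Reagents that add atoms: N,N-dimethylmethyleneiminium iodide, C=[N+](C)C.[I-]
Why: Eschenmoser methylenation of an aldehyde (Mannich reaction, then loss of dimethylamine); after methylenation no α-hydrogen remains, so the β-alkoxy group cannot eliminate.

Step 23
Reactants: 32 enal
Product: 33 2-[(4R)-2,2-dimethyl-1,3-dioxolan-4-yl]acrylic acid
Conditions: NaClO2, NaH2PO4, 2-methyl-2-butene, t-BuOH/H2O, 0 °C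
Reagents that add atoms: sodium chlorite, [Na+].[O-]Cl=O
Why: Pinnick oxidation converts enals to acrylic acids without touching the alkene or the acetonide at this pH.

Step 24
Reactants: 29 C8 alcohol; 33 acrylic acid
Product: 34 C8 ester with acetonide-protected side chain
Conditions: 33, 2,4,6-trichlorobenzoyl chloride, Et3N, THF; then 29, DMAP, toluene, 0 → 23 °C
Reagents that add atoms: none
Why: Yamaguchi esterification acylates hindered secondary alcohols with α-substituted acrylic acids; the alcohol is added to the preformed mixed anhydride to limit its exposure to base.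

Step 25
Reactants: 34 acetonide ester
Product: 35 (3′R)-3′,4′-diol ester
Conditions: AcOH/H2O (4:1), 23 °C
Reagents that add atoms: none
Why: Terminal acetonides hydrolyse in aqueous acetic acid; the acidic medium also suppresses lactonisation of the diol onto the acrylate.

Step 26
Reactants: 35 diol ester
Product: 36 target (1R,6S,7R,8S,3′R)
Conditions: O2, hν (visible), methylene blue (cat.), MeCN, 0 °C
Reagents that add atoms: dioxygen, O=O
Why: Schenck ene reaction of singlet oxygen at the only electron-rich alkene: by the cis effect a hydrogen is taken from C14 on the more substituted side, giving C1–OOH and C10=C14 as in related germacranolide photo-oxygenations; C4=C5 is deactivated by its allylic oxygens, and C1 is set by attack on the outer face of C1=C10 in the preferred ring conformer.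

## Compound list

1 | (E)-but-2-enal | C/C=C/C=O | starting material
2 | (E)-1-(tert-butyldimethylsilyloxy)buta-1,3-diene | C=C/C=C/O[Si](C)(C)C(C)(C)C | intermediate
3 | 2-methoxy-5-methyl-1,4-benzoquinone | COC1=CC(=O)C(C)=CC1=O | starting material
4 | (5S,6R,10S) cycloadduct; = (4aS,5R,8aS)-5-(tert-butyldimethylsilyloxy)-3-methoxy-8a-methyl-4a,5,8,8a-tetrahydronaphthalene-1,4-dione | CC(C)(C)[Si](C)(C)O[C@H]1[C@H]2C(=O)C(OC)=CC(=O)[C@@]2(C)CC=C1 | intermediate
5 | (4aS,5R,8aS)-5-(tert-butyldimethylsilyloxy)-8a-methyl-2,3,4a,5,8,8a-hexahydronaphthalene-1,4-dione | CC(C)(C)[Si](C)(C)O[C@H]1[C@H]2C(=O)CCC(=O)[C@@]2(C)CC=C1 | intermediate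
6 | (4aS,5R,8aS)-5-(tert-butyldimethylsilyloxy)-8a-methyl-4-methylene-3,4,4a,5,8,8a-hexahydronaphthalen-1(2H)-one | CC(C)(C)[Si](C)(C)O[C@H]1[C@H]2C(=C)CCC(=O)[C@@]2(C)CC=C1 | intermediate
7 | (4aS,5R,8aS)-5-hydroxy-8a-methyl-4-methylene-3,4,4a,5,8,8a-hexahydronaphthalen-1(2H)-one | O[C@H]1[C@H]2C(=C)CCC(=O)[C@@]2(C)CC=C1 | intermediate
8 | 4-methoxybenzyl alcohol | COc1ccc(CO)cc1 | starting material
9 | vinyl acetate | C=COC(C)=O | starting material
10 | 4-methoxybenzyl vinyl ether | C=COCc1ccc(OC)cc1 | intermediate
11 | C6 O-[2-bromo-1-(4-methoxybenzyloxy)ethyl] acetal of 7 (acetal epimers) | BrCC(OCc1ccc(OC)cc1)O[C@H]1[C@H]2C(=C)CCC(=O)[C@@]2(C)CC=C1 | intermediate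
12 | tricyclic acetal, 8α-hydroperoxide (O6 and C11 β, cis-fused 2-(4-methoxybenzyloxy)tetrahydrofuran; C1 ketone; 4-methylene) | COc1ccc(COC2C[C@H]3[C@@H](O2)[C@H]4C(=C)CCC(=O)[C@@]4(C)C[C@@H]3OO)cc1 | intermediate (not isolated)
13 | tricyclic acetal, 8α-alcohol | COc1ccc(COC2C[C@H]3[C@@H](O2)[C@H]4C(=C)CCC(=O)[C@@]4(C)C[C@@H]3O)cc1 | intermediate
14 | tricyclic acetal, 8α-OTBS, C1 ketone, 4-methylene | COc1ccc(COC2C[C@H]3[C@@H](O2)[C@H]4C(=C)CCC(=O)[C@@]4(C)C[C@@H]3O[Si](C)(C)C(C)(C)C)cc1 | intermediate
15 | C1 alcohol of 14 (1β-OH) | COc1ccc(COC2C[C@H]3[C@@H](O2)[C@H]4C(=C)CC[C@@H](O)[C@@]4(C)C[C@@H]3O[Si](C)(C)C(C)(C)C)cc1 | intermediate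
16 | C1 O-alkyl S-methyl xanthate | COc1ccc(COC2C[C@H]3[C@@H](O2)[C@H]4C(=C)CC[C@@H](OC(=S)SC)[C@@]4(C)C[C@@H]3O[Si](C)(C)C(C)(C)C)cc1 | intermediate
17 | 1α-catechol boronate | COc1ccc(COC2C[C@H]3[C@@H](O2)[C@H]4C(=C)CC[C@H](B5Oc6ccccc6O5)[C@@]4(C)C[C@@H]3O[Si](C)(C)C(C)(C)C)cc1 | intermediate (not isolated)
18 | 1α-pinacol boronate, 4-methylene | COc1ccc(COC2C[C@H]3[C@@H](O2)[C@H]4C(=C)CC[C@H](B5OC(C)(C)C(C)(C)O5)[C@@]4(C)C[C@@H]3O[Si](C)(C)C(C)(C)C)cc1 | intermediate
19 | key precursor: 1α-pinacol boronate, 4β-O spiro-epoxide, 5α-H, 10α-CH3, 8α-OTBS, fused O6/C12 4-methoxybenzyl acetal | COc1ccc(COC2C[C@H]3[C@@H](O2)[C@H]4[C@]5(CO5)CC[C@H](B6OC(C)(C)C(C)(C)O6)[C@@]4(C)C[C@@H]3O[Si](C)(C)C(C)(C)C)cc1 | intermediate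
20 | lithium methyl(pinacolato)borate of 19 | [Li+].COc1ccc(COC2C[C@H]3[C@@H](O2)[C@H]4[C@]5(CO5)CC[C@H]([B-]6(C)OC(C)(C)C(C)(C)O6)[C@@]4(C)C[C@@H]3O[Si](C)(C)C(C)(C)C)cc1 | intermediate (not isolated)
21 | key product: (1(10)E,4E by CIP; ring bonds cis at C4=C5)-cyclodecadiene, C15-OH, 8-OTBS, O6/C11 cis, O8 trans to C11, fused 4-methoxybenzyl acetal | COc1ccc(COC2C[C@H]3[C@@H](O2)/C=C(/CO)CC/C=C(\C)C[C@@H]3O[Si](C)(C)C(C)(C)C)cc1 | intermediate
22 | C15,C8-bis(TBS) ether of 21 | COc1ccc(COC2C[C@H]3[C@@H](O2)/C=C(/CO[Si](C)(C)C(C)(C)C)CC/C=C(\C)C[C@@H]3O[Si](C)(C)C(C)(C)C)cc1 | intermediate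
23 | 6,12-lactol | OC1C[C@H]2[C@@H](O1)/C=C(/CO[Si](C)(C)C(C)(C)C)CC/C=C(\C)C[C@@H]2O[Si](C)(C)C(C)(C)C | intermediate
24 | cis-fused 6,12-lactone | O=C1C[C@H]2[C@@H](O1)/C=C(/CO[Si](C)(C)C(C)(C)C)CC/C=C(\C)C[C@@H]2O[Si](C)(C)C(C)(C)C | intermediate
25 | C11 (dimethylaminomethyl) lactone | CN(C)CC1C(=O)O[C@H]2/C=C(/CO[Si](C)(C)C(C)(C)C)CC/C=C(\C)C[C@H](O[Si](C)(C)C(C)(C)C)[C@@H]12 | intermediate (not isolated)
26 | C11 (trimethylammoniomethyl) lactone iodide | C[N+](C)(C)CC1C(=O)O[C@H]2/C=C(/CO[Si](C)(C)C(C)(C)C)CC/C=C(\C)C[C@H](O[Si](C)(C)C(C)(C)C)[C@@H]12.[I-] | intermediate (not isolated)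
27 | α-methylene lactone, C15-OTBS, C8-OTBS | C=C1C(=O)O[C@H]2/C=C(/CO[Si](C)(C)C(C)(C)C)CC/C=C(\C)C[C@H](O[Si](C)(C)C(C)(C)C)[C@@H]12 | intermediate
28 | α-methylene lactone C8,C15-diol | C=C1C(=O)O[C@H]2/C=C(/CO)CC/C=C(\C)C[C@H](O)[C@@H]12 | intermediate
29 | α-methylene lactone, C15-OAc, C8-OH | C=C1C(=O)O[C@H]2/C=C(/COC(C)=O)CC/C=C(\C)C[C@H](O)[C@@H]12 | intermediate
30 | (R)-2-(2,2-dimethyl-1,3-dioxolan-4-yl)ethanol | OCC[C@@H](OC1(C)C)CO1 | starting material
31 | (R)-2-(2,2-dimethyl-1,3-dioxolan-4-yl)acetaldehyde | O=CC[C@@H]1COC(C)(C)O1 | intermediate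
32 | 2-[(4R)-2,2-dimethyl-1,3-dioxolan-4-yl]prop-2-enal | O=CC(=C)[C@@H]1COC(C)(C)O1 | intermediate
33 | 2-[(4R)-2,2-dimethyl-1,3-dioxolan-4-yl]acrylic acid | OC(=O)C(=C)[C@@H]1COC(C)(C)O1 | intermediate
34 | C8 ester of 29 with 33 (acetonide) | C=C1C(=O)O[C@H]2/C=C(/COC(C)=O)CC/C=C(\C)C[C@H](OC(=O)C(=C)[C@@H]3COC(C)(C)O3)[C@@H]12 | intermediate
35 | C8 (3′R)-3′,4′-dihydroxy-2′-methylenebutanoate with (E)-C1=C10 | C=C1C(=O)O[C@H]2/C=C(/COC(C)=O)CC/C=C(\C)C[C@H](OC(=O)C(=C)[C@@H](O)CO)[C@@H]12 | intermediate
36 | (1R,6S,7R,8S)-15-acetoxy-1-hydroperoxy-8-[(3R)-3,4-dihydroxy-2-methylenebutanoyloxy]germacra-4,10(14),11(13)-trien-12,6-olide (CNP0307408.1) | C=C1C(=O)O[C@H]2/C=C(/COC(C)=O)CC[C@@H](OO)C(=C)C[C@H](OC(=O)C(=C)[C@@H](O)CO)[C@@H]12 | target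

## Step count and risks

Total: 26 steps. Longest linear sequence: 22 steps (steps 1–5, 7–20, 24–26); steps 6 and 21–23 are side branches.

**Step 14 (key step, proposed new method).** Most likely failure: the borate forms but the epoxide C–O bond does not ionise, or under Lewis-acid activation a hydride shift to the C15 aldehyde outruns C5–C10 cleavage. Fallback, with established operations and the sulfate/sulfonate ester class of nucleofuge for which this borate fragmentation is precedented: it sets out from 18 and returns at 21. The 4(15)-alkene is dihydroxylated from the β face (OsO4 cat., N-methylmorpholine N-oxide) to the 4β,15-diol F1. This is closed with 1,1′-sulfonyldiimidazole/NaH to the 4,15-cyclic sulfate F2, the one sulfonate-type leaving group that is stable on a fully substituted carbon. CH3Li at −78 °C then triggers the same antiperiplanar fragmentation and gives the lithium C15 sulfate monoester F3. Brief treatment with catalytic H2SO4 in moist THF at 0 °C hydrolyses it to 21.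

**Step 12.** Most likely failure: poor chain propagation at the neopentyl-type C1 (hydrogen abstraction to C1–H) or insufficient facial discrimination in C–B bond formation. Fallback, which forms the C1–H bond last instead: from 14, returning at 19. KN(SiMe3)2/PhNTf2 gives the C1 enol triflate F4; B2pin2, PdCl2(dppf) and KOAc give the alkenyl boronate F5; dimethyldioxirane epoxidises the 4(15)-alkene to F6. Hydrogenation with the cationic complex [Ir(cod)(PCy3)(py)]PF6 is then relied on to bind the acetal oxygen O6 and deliver hydrogen to the β face it covers, giving 19; an undirected catalyst would give the C1 epimer.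

**Step 13.** Most likely failure: oxygen transfer to the α face, or competing oxidation of the C–B bond. Fallback with the opposite facial outcome: from 18, returning at 19. NBS in aqueous THF places bromine on the face the dioxirane would have attacked and water on the other face of C4, giving bromohydrin F7; K2CO3 in MeOH closes it to 19.

**Step 2.** Most likely failure: low enantioselectivity, stepwise Mukaiyama–Michael addition of the silyl dienol ether, or loss of regiocontrol under Lewis acid. Fallback by auxiliary control without Lewis acid: from 1 and 3, returning at 7. Deprotonation of 1 (KOt-Bu) and acylation with (S)-2-methoxy-2-phenylacetyl chloride give the dienyl ester F8. Thermal cycloaddition with 3 gives the diastereomeric adducts, from which F9 is separated. Reduction and methylenation as in steps 3 and 4 give dione F10 and methylene ketone F11, and K2CO3/MeOH removes the auxiliary to give 7. The enantiomer of the auxiliary is used if it favours F9 better.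

**Step 26.** Most likely failure: attack on the wrong face of C1=C10, hydrogen abstraction from C2 or C9 instead of C14, or competing reaction at C4=C5. Fallback, which moves the ene reaction to a conformationally different substrate and carries a masked peroxide: from 29, returning at 36. Photo-oxygenation of 29 in a non-polar solvent, where the free C8 hydroxyl can steer the oxidant by hydrogen bonding, gives hydroperoxide F12. 2-Methoxypropene/pyridinium tosylate masks it as the peroxyketal F13. Yamaguchi acylation with 33 gives F14, and the aqueous acetic acid of step 25 removes both the peroxyketal and the acetonide to give 36.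

Further compounds
F1 | step 14 | 4β,15-diol of 18 | COc1ccc(COC2C[C@H]3[C@@H](O2)[C@H]4[C@](O)(CO)CC[C@H](B5OC(C)(C)C(C)(C)O5)[C@@]4(C)C[C@@H]3O[Si](C)(C)C(C)(C)C)cc1
F2 | step 14 | 4,15-cyclic sulfate | COc1ccc(COC2C[C@H]3[C@@H](O2)[C@H]4[C@]5(COS(=O)(=O)O5)CC[C@H](B6OC(C)(C)C(C)(C)O6)[C@@]4(C)C[C@@H]3O[Si](C)(C)C(C)(C)C)cc1
F3 | step 14 | lithium C15 sulfate monoester of 21 | [Li+].COc1ccc(COC2C[C@H]3[C@@H](O2)/C=C(/COS(=O)(=O)[O-])CC/C=C(\C)C[C@@H]3O[Si](C)(C)C(C)(C)C)cc1
F4 | step 12 | C1 enol triflate of 14 | COc1ccc(COC2C[C@H]3[C@@H](O2)[C@H]4C(=C)CC=C(OS(=O)(=O)C(F)(F)F)[C@@]4(C)C[C@@H]3O[Si](C)(C)C(C)(C)C)cc1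
F5 | step 12 | C1 alkenyl pinacol boronate | COc1ccc(COC2C[C@H]3[C@@H](O2)[C@H]4C(=C)CC=C(B5OC(C)(C)C(C)(C)O5)[C@@]4(C)C[C@@H]3O[Si](C)(C)C(C)(C)C)cc1
F6 | step 12 | C1 alkenyl pinacol boronate 4β-O spiro-epoxide | COc1ccc(COC2C[C@H]3[C@@H](O2)[C@H]4[C@]5(CO5)CC=C(B6OC(C)(C)C(C)(C)O6)[C@@]4(C)C[C@@H]3O[Si](C)(C)C(C)(C)C)cc1
F7 | step 13 | 15-bromo-4β-hydroxy bromohydrin of 18 | COc1ccc(COC2C[C@H]3[C@@H](O2)[C@H]4[C@](O)(CBr)CC[C@H](B5OC(C)(C)C(C)(C)O5)[C@@]4(C)C[C@@H]3O[Si](C)(C)C(C)(C)C)cc1
F8 | step 2 | (1E)-buta-1,3-dien-1-yl (2S)-methoxy(phenyl)acetate | C=C/C=C/OC(=O)[C@@H](OC)c1ccccc1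
F9 | step 2 | cycloadduct with C6 (2S)-methoxy(phenyl)acetate | O=C(O[C@H]1[C@H]2C(=O)C(OC)=CC(=O)[C@@]2(C)CC=C1)[C@@H](OC)c1ccccc1
F10 | step 2 | cis-decal-7-ene-1,4-dione C6 (2S)-methoxy(phenyl)acetate | O=C(O[C@H]1[C@H]2C(=O)CCC(=O)[C@@]2(C)CC=C1)[C@@H](OC)c1ccccc1
F11 | step 2 | 4-methylene ketone C6 (2S)-methoxy(phenyl)acetate | O=C(O[C@H]1[C@H]2C(=C)CCC(=O)[C@@]2(C)CC=C1)[C@@H](OC)c1ccccc1
F12 | step 26 | 1-hydroperoxide of 29 with C10=C14 | C=C1C(=O)O[C@H]2/C=C(/COC(C)=O)CC[C@@H](OO)C(=C)C[C@H](O)[C@@H]12
F13 | step 26 | 2-methoxyprop-2-yl peroxyketal of F12 | C=C1C(=O)O[C@H]2/C=C(/COC(C)=O)CC[C@@H](OOC(C)(C)OC)C(=C)C[C@H](O)[C@@H]12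
F14 | step 26 | C8 ester of F13 with 33 | C=C1C(=O)O[C@H]2/C=C(/COC(C)=O)CC[C@@H](OOC(C)(C)OC)C(=C)C[C@H](OC(=O)C(=C)[C@@H]3COC(C)(C)O3)[C@@H]12
A1 | alternative 1 | (E)-alkene with C3 hydroxyl and C4≡C5 alkyne | OCC/C=C(\C)C[C@H](O[Si](C)(C)C(C)(C)C)[C@@H](CC(OC)OC)[C@@H](OCc1ccc(OC)cc1)C#CCO[Si](C(C)C)(C(C)C)C(C)C
A2 | alternative 2 | cis-fused α-methylene lactone with C15 acetate and C8 silyl ether | C=C1C(=O)O[C@H]2/C=C(/COC(C)=O)CC/C=C(\C)C[C@H](O[Si](C)(C)C(C)(C)C)[C@@H]12
A3 | alternative 3 | cyclodecadiene with C15 triisopropylsilyl ether, C6 4-methoxybenzyl ether and C12 dimethyl acetal | COc1ccc(CO[C@H]2/C=C(/CO[Si](C(C)C)(C(C)C)C(C)C)CC/C=C(\C)C[C@H](O[Si](C)(C)C(C)(C)C)[C@H]2CC(OC)OC)cc1
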